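## The problem

Mulberrofuran V (16) is a 2-arylbenzofuran. C2 of a 6-hydroxybenzofuran is bonded to C1' of a resorcinol ring B, and both neighbours of that bond, C2' and C6', carry 3-methylbut-2-enyl chains. There is no stereocentre. The side-chain alkenes end in two identical methyl groups and ring B is symmetric about the C1'–C4' axis, so neither E/Z nor axial isomerism arises; the task is regiochemistry and the order of events. Two carbon chains must go onto C2' and C6', each wedged between the aryl–aryl bond and an oxygen, and none onto C4', the site between the two oxygens that directed metalation would favour. The carbon attached to C1' is thus flanked by two ortho substituents, so any furan synthesis that adds a nucleophile to a carbonyl at that carbon meets the hindrance of a 2,6-dialkylbenzoate. The fragile elements are the two ortho-prenylphenol units (C3'–OH beside the C2' chain, C5'–OH beside the C6' chain). Acid protonates the trisubstituted alkene to a tertiary cation that the neighbouring oxygen traps as a 2,2-dimethylchroman, and the electron-rich triol is easily oxidised. The enabling feature is that each side chain is an allyl group (aryl–CH2–CH=) capped by an isopropylidene unit. A terminal allyl group would give only a secondary cation and so survives the acid that unmasks the phenols, and the cap can be added afterwards by metathesis. The two allyl groups are meta to each other across C1' and cannot close a ring with each other.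

## Retrosynthesis

**16 ⇒ 14 + 15.** The two CH=C(CH3)2 double bonds are cut, leading to triol 14 with two terminal allyl groups and to 2-methylbut-2-ene (15). Cutting the aryl–CH2 bonds instead would bring the acid-sensitive alkenes in early and raise the question of attack at the wrong allyl terminus. The chosen cut leaves every earlier step to deal only with robust terminal alkenes. The forward reaction must favour cross- over self-metathesis, tolerate three free phenols and leave the allyl double bonds where they are.

**14 ⇒ 13.** No skeletal bond is cut; the two ring B phenols are masked as methoxymethyl ethers in 13. These ethers withstand bromination, palladium, hydride and carbonate base. Their removal needs acid, which at this stage meets only terminal allyl groups. The ring A phenol needs no mask here because it emerges free from the ring closure.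

**13 ⇒ 11 (through 12).** The furan O1–C2 bond is cut, giving diarylalkyne 11, whose deacetylated form 12 closes by attack of the ortho oxygen on the alkyne. The neighbouring cut, C2=C3 by ylide attack on an ester of the ring B acid, needs a tetrahedral intermediate at a carbonyl flanked by two allyl groups. A C2–C1' biaryl coupling needs a 2,6-disubstituted aryl metal and a separately made 2-functionalised benzofuran. In 11 the crowded ring carries only a linear two-carbon rod. The forward step must remove two acetates and close the ring without moving the allyl double bonds.

**11 ⇒ 8 + 10.** The C(sp)–C(aryl) bond that becomes C3–C3a is cut, giving ring B alkyne 8 and ring A iodide 10; this is the convergent junction. The reacting alkyne carbon is remote from the ortho substituents. Iodide 10 is the diacetate of commercial 4-iodoresorcinol (9); the acetates make the iodide less electron-rich and fall off in the next step. The coupling must be faster than any Heck-type reaction of the allyl groups.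

**8 ⇒ 7 ⇒ 6 ⇒ 5.** The terminal alkyne carbon is removed, so 8 comes from aldehyde 7 by one-carbon homologation. Aldehyde 7 comes from ester 5 by reduction to alcohol 6 and re-oxidation. Hydride is the only nucleophile that has to add to the flanked ester carbonyl, and the homologation reagent meets an aldehyde, not an ester.

**5 ⇒ 3 + 4, 3 ⇒ 2 ⇒ 1.** Both aryl–CH2 bonds are cut, giving dibromide 3 and allyltributylstannane (4). Dibromide 3 comes from bromination of bis-ether 2, where each of C2 and C6 is para to one ether and ortho to the other. Ether 2 is the protected form of methyl 3,5-dihydroxybenzoate (1). A double Claisen rearrangement of the bis-allyl ether of 1 would be shorter, but it partitions between C2/C6 and C4; it is kept as a fallback. The coupling has to work twice at bromides with two ortho neighbours.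

## Roads not taken

**Alternative 1:** The furan C2=C3 bond is cut. In the forward direction an acyloxybenzylphosphonium salt A2, made from the 2,6-diprenylated ring B acid and a 2-hydroxybenzylphosphonium salt, is deprotonated. The ylide attacks the ester carbonyl and the phosphine oxide is lost, giving the fully protected benzofuran A1.
- Merits: it is convergent, joins the halves through a simple ester, and needs no alkyne chemistry. It is about three operations shorter on the ring B line than the chosen plan, which is a real advantage.
- Weak point 1: the ester carbonyl of A2 sits between two ortho CH2 groups. Saponification to the acid, acylation to A2 and the ylide addition all need a tetrahedral intermediate at a mesitoate-like centre.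
- Weak point 2: A1 already carries both prenyl groups. Removing its three acetal groups needs acid beside two ortho-prenyl oxygens, which is where chroman formation starts.
- Comparison: the chosen plan accepts the extra steps and a ruthenium step. In return, only hydride has to add to the hindered ester, and all acid is used while the side chains are still terminal allyl groups.

**Alternative 2:** Both aryl–CH2 bonds of the prenyl groups are cut as C–H functionalisations. 3,5-Bis(methoxymethoxy)benzoic acid A4 would be ruthenated at each ortho C–H bond under carboxylate direction and coupled with 2-methylbut-3-en-2-ol A5, giving the diprenyl acid A3 in one step.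
- Merits: no halogenation, no tin and no separate capping step. The whole side chain arrives from a bulk alcohol, and the ring B sequence would be shorter by about three steps. The chosen plan cannot match this step and atom economy.
- Weak point 1: each ortho C–H bond of A4 lies between the carboxylate and an ether oxygen, so both metalations occur at 1,2,3-trisubstituted sites. The second must occur on an already twisted, more hindered acid.
- Weak point 2: linear against branched allyl transfer, migration of the new double bond into conjugation, and protodecarboxylation of an electron-rich di-ortho-substituted acid are all open questions for this pattern.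
- Weak point 3: A3 must still be converted through A2 into A1, so both weak points of Alternative 1 are inherited.
- Comparison: the chosen plan forms each aryl–carbon bond at a defined C–Br bond, uses only established reaction classes, and keeps the order "acid first, trisubstituted alkenes last".

**Alternative 3:** Ring B itself is cut at C3'–C4' and C5'–C6'. Heating cyclobutenone A7 (two prenyl groups and the silylated benzofuranyl group on the four-membered ring) with ethynyl triisopropylsilyl ether A8 would open it to a vinylketene. This adds the alkyne, reopens, closes in a six-electron electrocyclisation and tautomerises to the monosilylated resorcinol A6.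
- Merits: the substitution pattern of ring B is fixed by construction. The conditions are neutral and thermal, so the prenyl groups are safe, and the silyl ethers would come off with fluoride. It therefore solves the acid problem as well as the chosen plan does.
- Weak point 1: A7 is a fully substituted, unsymmetrical cyclobutenone bearing a heteroaryl group. It is a multistep target with its own regiochemical problem, and the benzofuran must exist before ring B is made.
- Weak point 2: the crowded vinylketene must accept the alkyne between two substituents, and A8 is a sensitive reagent.
- Weak point 3: the oxygenation pattern of ring B can be bought as 1, so building the ring from scratch spends steps on something already available.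
- Comparison: the chosen plan is shorter once the preparation of A7 is counted.

Key step: step 11

Assumption: 4-iodoresorcinol (9) is treated as a purchasable starting material; if it has to be made, it is the one-step iodination product of resorcinol.

## Route

Step 1
Reactants: 1 methyl 3,5-dihydroxybenzoate
Product: 2 methyl 3,5-bis(methoxymethoxy)benzoate
Conditions: MOMCl (2.6 equiv), iPr2NEt (3 equiv), CH2Cl2, 0 °C to rt
Reagents that add atoms: chloromethyl methyl ether, COCCl
Why: O-alkylation of both phenols by the α-chloro ether (Williamson-type acetal formation); the resulting ethers survive bromination, palladium, hydride and carbonate base and are later removed by dilute acid.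

Step 2
Reactants: 2 methyl 3,5-bis(methoxymethoxy)benzoate
Product: 3 methyl 2,6-dibromo-3,5-bis(methoxymethoxy)benzoate
Conditions: NBS (2.1 equiv), MeCN, 0 °C to rt, dark
Reagents that add atoms: N-bromosuccinimide, O=C1CCC(=O)N1Br
Why: Electrophilic aromatic bromination; C2 and C6 are each para to one ether oxygen and ortho to the other while C4 is shielded between both, the pattern known for dihalogenation of 3,5-dialkoxybenzoates, and NBS in MeCN keeps strong acid away from the acetals.

Step 3
Reactants: 3 methyl 2,6-dibromo-3,5-bis(methoxymethoxy)benzoate, 4 allyltributylstannane
Product: 5 methyl 2,6-diallyl-3,5-bis(methoxymethoxy)benzoate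
Conditions: Pd(PPh3)4 (10 mol%), 4 (3 equiv), DMF, 95 °C, degassed
Reagents that add atoms: none
Why: Twofold Stille coupling; zerovalent palladium inserts into each C–Br bond, the allyl group is transferred from tin and reductive elimination forms the aryl–CH2 bond, a reaction well known for ortho-bromobenzoates that carry a neighbouring alkoxy group; heating is stopped once the dibromide is consumed to limit double-bond migration.

Step 4
Reactants: 5 methyl 2,6-diallyl-3,5-bis(methoxymethoxy)benzoate
Product: 6 [2,6-diallyl-3,5-bis(methoxymethoxy)phenyl]methanol
Conditions: LiAlH4 (1.5 equiv), THF, 0 °C to rt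
Reagents that add atoms: none
Why: Hydride reduction of the ester to the primary alcohol; the small hydride reaches the doubly flanked carbonyl where hydroxide would not, and terminal alkenes and acetals are inert.

Step 5
Reactants: 6 [2,6-diallyl-3,5-bis(methoxymethoxy)phenyl]methanol
Product: 7 2,6-diallyl-3,5-bis(methoxymethoxy)benzaldehyde
Conditions: Dess–Martin periodinane (1.3 equiv), CH2Cl2, rt
Reagents that add atoms: none
Why: Dess–Martin oxidation (ligand exchange at iodine, then loss of the carbinol hydrogen) stops cleanly at the aldehyde under near-neutral conditions that leave allyl groups and acetals alone.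

Step 6
Reactants: 7 2,6-diallyl-3,5-bis(methoxymethoxy)benzaldehyde
Product: 8 2,4-diallyl-3-ethynyl-1,5-bis(methoxymethoxy)benzene
Conditions: Ohira–Bestmann reagent (1.5 equiv), K2CO3 (2 equiv), MeOH, 0 °C to rt
Reagents that add atoms: dimethyl (1-diazo-2-oxopropyl)phosphonate, COP(=O)(OC)C(=[N+]=[N-])C(C)=O
Why: Seyferth–Gilbert homologation in its Ohira–Bestmann form; methanolysis frees the diazomethylphosphonate anion, which adds to the aldehyde, loses dimethyl phosphate and N2 to an alkylidene carbene and rearranges by 1,2-hydrogen shift to the terminal alkyne, while the carbonate base is too weak to move the allyl double bonds.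

Step 7
Reactants: 9 4-iodoresorcinol
Product: 10 4-iodo-1,3-phenylene diacetate
Conditions: Ac2O (2.5 equiv), DMAP (cat.), pyridine, 0 °C to rt
Reagents that add atoms: acetic anhydride, CC(=O)OC(C)=O
Why: Acylation of both phenols; the acetates make the iodide less electron-rich for oxidative addition, prevent phenoxide side reactions during coupling and are removed by the base that closes the furan.

Step 8
Reactants: 8 2,4-diallyl-3-ethynyl-1,5-bis(methoxymethoxy)benzene, 10 4-iodo-1,3-phenylene diacetate
Product: 11 4-{[2,6-diallyl-3,5-bis(methoxymethoxy)phenyl]ethynyl}-1,3-phenylene diacetate
Conditions: PdCl2(PPh3)2 (5 mol%), CuI (10 mol%), Et3N, THF, 45 °C, degassed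
Reagents that add atoms: none
Why: Sonogashira coupling; oxidative addition of the aryl iodide, transmetalation from the cuprous acetylide and reductive elimination form the C(sp)–C(aryl) bond at an alkyne carbon remote from the ortho substituents, and the aryl iodide reacts far faster than the allyl alkenes could insert.

Step 9
Reactants: 11 4-{[2,6-diallyl-3,5-bis(methoxymethoxy)phenyl]ethynyl}-1,3-phenylene diacetate
Product: 13 2-[2,6-diallyl-3,5-bis(methoxymethoxy)phenyl]benzofuran-6-ol, via resorcinol alkyne 12 (not isolated)
Conditions: Cs2CO3 (3 equiv), MeOH/DMF (1:4), 60 °C
Reagents that add atoms: none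
Why: Methanolysis of both aryl acetates gives the ortho-alkynylphenoxide, which closes the furan by 5-endo-dig attack of oxygen on the alkyne carbon bearing ring B and protonation at C3, a known route from ortho-acetoxy diarylalkynes to 2-arylbenzofurans; carbonate at this temperature does not isomerise allylarenes.

Step 10
Reactants: 13 2-[2,6-diallyl-3,5-bis(methoxymethoxy)phenyl]benzofuran-6-ol
Product: 14 4,6-diallyl-5-(6-hydroxybenzofuran-2-yl)benzene-1,3-diol
Conditions: 3 M HCl (aq.), MeOH, 50 °C, Ar
Reagents that add atoms: none
Why: Acid-catalysed acetal cleavage through the oxocarbenium ion, which methanol carries off as dimethoxymethane; the terminal allyl groups would give only secondary cations and do not add the neighbouring phenols under these conditions, and the benzofuran is acid-stable.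

Step 11
Reactants: 14 4,6-diallyl-5-(6-hydroxybenzofuran-2-yl)benzene-1,3-diol, 15 2-methylbut-2-ene
Product: 16 Mulberrofuran V, 5-(6-hydroxybenzofuran-2-yl)-4,6-bis(3-methylbut-2-enyl)benzene-1,3-diol
Conditions: second-generation Grubbs catalyst RuCl2(H2IMes)(PCy3)(=CHPh) (10 mol%), 15/CH2Cl2 (1:1), rt, Ar, stopped at full conversion
Reagents that add atoms: none
Why: Twofold olefin cross-metathesis by the Chauvin mechanism: after loss of PCy3 the ruthenium benzylidene exchanges with a terminal allyl alkene of 14, and the resulting side-chain alkylidene forms a metallacyclobutane with 15 whose cycloreversion releases the aryl–CH2–CH=C(CH3)2 unit; each event is balanced by one molecule of propene, which leaves as a gas. The closest known reaction type is the conversion of ortho-allylphenols into ortho-prenylphenols with 2-methylbut-2-ene, here carried out twice on one ring. No ring is closed and no stereocentre is formed, and the new alkenes bear two identical methyl groups, so no E/Z question arises. The step needs cross- over self-metathesis, which the large excess of 15 as co-solvent secures. The trisubstituted product alkenes are too hindered to re-enter the cycle and therefore accumulate. Ring closure between the side chains is impossible because they are meta to each other across C1', and the furan C2=C3 bond is part of an aromatic system and does not engage. The catalyst tolerates the three free phenols, and because no acid is present the ortho-prenylphenols formed cannot cyclise to chromans. A short reaction time limits ruthenium hydride-mediated migration of the allyl double bonds.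

## Compound list

1 | methyl 3,5-dihydroxybenzoate | COC(=O)c1cc(O)cc(O)c1 | starting material
2 | methyl 3,5-bis(methoxymethoxy)benzoate | COCOc1cc(OCOC)cc(c1)C(=O)OC | intermediate
3 | methyl 2,6-dibromo-3,5-bis(methoxymethoxy)benzoate | COCOc1cc(OCOC)c(Br)c(C(=O)OC)c1Br | intermediate
4 | allyltributylstannane | C=CC[Sn](CCCC)(CCCC)CCCC | starting material
5 | methyl 2,6-diallyl-3,5-bis(methoxymethoxy)benzoate | C=CCc1c(OCOC)cc(OCOC)c(CC=C)c1C(=O)OC | intermediate
6 | [2,6-diallyl-3,5-bis(methoxymethoxy)phenyl]methanol | C=CCc1c(OCOC)cc(OCOC)c(CC=C)c1CO | intermediate
7 | 2,6-diallyl-3,5-bis(methoxymethoxy)benzaldehyde | C=CCc1c(OCOC)cc(OCOC)c(CC=C)c1C=O | intermediate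
8 | 2,4-diallyl-3-ethynyl-1,5-bis(methoxymethoxy)benzene | C#Cc1c(CC=C)c(OCOC)cc(OCOC)c1CC=C | intermediate
9 | 4-iodoresorcinol (4-iodobenzene-1,3-diol) | Oc1ccc(I)c(O)c1 | starting material
10 | 4-iodo-1,3-phenylene diacetate | CC(=O)Oc1ccc(I)c(OC(C)=O)c1 | intermediate
11 | 4-{[2,6-diallyl-3,5-bis(methoxymethoxy)phenyl]ethynyl}-1,3-phenylene diacetate | CC(=O)Oc1ccc(C#Cc2c(CC=C)c(OCOC)cc(OCOC)c2CC=C)c(OC(C)=O)c1 | intermediate
12 | 4-{[2,6-diallyl-3,5-bis(methoxymethoxy)phenyl]ethynyl}benzene-1,3-diol | Oc1ccc(C#Cc2c(CC=C)c(OCOC)cc(OCOC)c2CC=C)c(O)c1 | intermediate
13 | 2-[2,6-diallyl-3,5-bis(methoxymethoxy)phenyl]benzofuran-6-ol | C=CCc1c(OCOC)cc(OCOC)c(CC=C)c1-c1cc2ccc(O)cc2o1 | intermediate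
14 | 4,6-diallyl-5-(6-hydroxybenzofuran-2-yl)benzene-1,3-diol | C=CCc1c(O)cc(O)c(CC=C)c1-c1cc2ccc(O)cc2o1 | intermediate
15 | 2-methylbut-2-ene | CC=C(C)C | starting material
16 | Mulberrofuran V | CC(C)=CCc1c(O)cc(O)c(CC=C(C)C)c1-c1cc2ccc(O)cc2o1 | target

## Step count and least certain steps

Total: 11 steps. Longest linear sequence: 10 steps (steps 1–6 and 8–11 from compound 1); the ring A branch is one step (step 7).

**Step 11 (key step).**
- Risk: ruthenium hydride species may move the allyl double bonds into conjugation with ring B, after which metathesis shortens the chain. The ortho phenols may also chelate the ruthenium alkylidene, slowing turnover so that the reaction stalls after the first side chain or drifts towards intermolecular self-metathesis.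
- Fallback: triol 14 is peracetylated (Ac2O, pyridine) to 4,6-diallyl-5-(6-acetoxybenzofuran-2-yl)-1,3-phenylene diacetate F1. The same cross-metathesis with 15 on F1 gives Mulberrofuran V triacetate F2. Methanolysis with K2CO3 in MeOH at 0 °C to rt, a base treatment that does not affect prenyl groups, returns to 16. The detour costs two steps and keeps the key bond formation unchanged.

**Step 3.**
- Risk: the second oxidative addition takes place at a more electron-rich bromide with two ortho neighbours and may be slow. Long heating then favours protodebromination and palladium hydride-induced migration of the allyl double bond.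
- Fallback: ester 1 is O-allylated (allyl bromide, K2CO3, acetone, reflux) to methyl 3,5-bis(allyloxy)benzoate F3. Heating F3 in N,N-diethylaniline at about 200 °C brings about a double aromatic Claisen rearrangement. The meta ester biases migration towards C2 and C6, giving methyl 2,6-diallyl-3,5-dihydroxybenzoate F4 after separation from the isomers that carry an allyl group at C4. Protection with MOMCl and iPr2NEt returns to 5. This route is free of tin and palladium but pays with a separation.

**Step 6.**
- Risk: addition of the diazophosphonate anion to an aldehyde flanked by two allyl groups may be slow, so that decay of the reagent in methanol outruns the homologation.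
- Fallback: Corey–Fuchs sequence. Aldehyde 7 with CBr4 and PPh3 in CH2Cl2 at 0 °C gives 2,4-diallyl-3-(2,2-dibromovinyl)-1,5-bis(methoxymethoxy)benzene F5. Treatment with n-BuLi (2.1 equiv) in THF at −78 °C and aqueous quench (bromine–lithium exchange, then carbenoid rearrangement) returns to 8.

**Step 9.**
- Risk: the 5-endo-dig closure attacks an alkyne carbon bearing an electron-rich, 2,6-disubstituted aryl group and is further slowed by the para phenoxide on ring A. The reaction may stop at the deacetylated stage, and prolonged heating with base could then move the allyl double bonds.
- Fallback: Castro–Stephens coupling, which forms the C–C and C–O bonds in one operation on copper. Alkyne 8 is converted with CuI and aqueous NH3 in EtOH into the cuprous acetylide of 8, F6. Heating F6 with free 4-iodoresorcinol (9) in pyridine at 110 °C gives 13 directly, bypassing 10 and 11.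

## Further compounds

F1 | step 11 | 4,6-diallyl-5-(6-acetoxybenzofuran-2-yl)-1,3-phenylene diacetate | C=CCc1c(OC(C)=O)cc(OC(C)=O)c(CC=C)c1-c1cc2ccc(OC(C)=O)cc2o1
F2 | step 11 | Mulberrofuran V triacetate | CC(C)=CCc1c(OC(C)=O)cc(OC(C)=O)c(CC=C(C)C)c1-c1cc2ccc(OC(C)=O)cc2o1
F3 | step 3 | methyl 3,5-bis(allyloxy)benzoate | C=CCOc1cc(OCC=C)cc(c1)C(=O)OC
F4 | step 3 | methyl 2,6-diallyl-3,5-dihydroxybenzoate | C=CCc1c(O)cc(O)c(CC=C)c1C(=O)OC
F5 | step 6 | 2,4-diallyl-3-(2,2-dibromovinyl)-1,5-bis(methoxymethoxy)benzene | BrC(Br)=Cc1c(CC=C)c(OCOC)cc(OCOC)c1CC=C
F6 | step 9 | cuprous acetylide of 8, {[2,6-diallyl-3,5-bis(methoxymethoxy)phenyl]ethynyl}copper | [Cu]C#Cc1c(CC=C)c(OCOC)cc(OCOC)c1CC=C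
A1 | alternative 1 | 2-[3,5-bis(methoxymethoxy)-2,6-bis(3-methylbut-2-enyl)phenyl]-6-(methoxymethoxy)benzofuran | CC(C)=CCc1c(OCOC)cc(OCOC)c(CC=C(C)C)c1-c1cc2ccc(OCOC)cc2o1
A2 | alternative 1 | {2-[3,5-bis(methoxymethoxy)-2,6-bis(3-methylbut-2-enyl)benzoyloxy]-4-(methoxymethoxy)benzyl}triphenylphosphonium bromide | CC(C)=CCc1c(OCOC)cc(OCOC)c(CC=C(C)C)c1C(=O)Oc1cc(OCOC)ccc1C[P+](c1ccccc1)(c1ccccc1)c1ccccc1.[Br-]
A3 | alternative 2 | 3,5-bis(methoxymethoxy)-2,6-bis(3-methylbut-2-enyl)benzoic acid | CC(C)=CCc1c(OCOC)cc(OCOC)c(CC=C(C)C)c1C(=O)O
A4 | alternative 2 | 3,5-bis(methoxymethoxy)benzoic acid | COCOc1cc(OCOC)cc(c1)C(=O)O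
A5 | alternative 2 | 2-methylbut-3-en-2-ol | C=CC(C)(C)O
A6 | alternative 3 | 2,4-bis(3-methylbut-2-enyl)-5-(triisopropylsilyloxy)-3-[6-(triisopropylsilyloxy)benzofuran-2-yl]phenol | CC(C)=CCc1c(O)cc(O[Si](C(C)C)(C(C)C)C(C)C)c(CC=C(C)C)c1-c1cc2ccc(O[Si](C(C)C)(C(C)C)C(C)C)cc2o1
A7 | alternative 3 | 2,4-bis(3-methylbut-2-enyl)-3-[6-(triisopropylsilyloxy)benzofuran-2-yl]cyclobut-2-en-1-one (racemic) | CC(C)=CCC1C(=O)C(CC=C(C)C)=C1c1cc2ccc(O[Si](C(C)C)(C(C)C)C(C)C)cc2o1
A8 | alternative 3 | ethynyl triisopropylsilyl ether | C#CO[Si](C(C)C)(C(C)C)C(C)C
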